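**Retrosynthetic overview**

1. All 26 carbons come from dimethyl hexadecanedioate 1 and pentane-2,4-dione 2, the latter used as its dilithio dianion 3.
2. C–C disconnection: hexaketone 4 (two 2,4,6-triketone termini on a (CH2)14 chain) is cut at both acyl bonds to 1 and two 3.
3. Rings A and B (formed first, together): each resorcinol of bis-resorcinol 5 is opened by a retro-aldol cut to a triketone terminus of 4, copying the aldol aromatisation of alkylresorcinol synthase.
4. Macrocycle (formed last): the diaryl ether C–O bond of target 6 is cut to unprotected 5, copying the oxidative phenol coupling that closes the ring in the plant.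
5. Three steps, no protecting groups, no stereocentre to set.

Assumption: the target (robustol) has no stereocentre and its 20-membered ring is too large for stable atropisomers, so it is achiral and the structure given is its only stereoisomer.

**Route**

Step 1
Reactants: 1 dimethyl hexadecanedioate; 2 pentane-2,4-dione (acetylacetone)
Product: 4 hexacosane-2,4,6,21,23,25-hexaone, via dilithioacetylacetone 3 (not isolated)
Conditions: 2 (5 equiv), LiN(iPr)2 (10 equiv), THF, −78 to 0 °C; then 1 (1 equiv), 0 °C to rt, 4 h; aq HCl; recrystallise (MeOH)
Reagents that add atoms: none
Why: Hauser–Harris acylation of a β-diketone 1,3-dianion (Claisen-type condensation) occurs only at the terminal carbanion of 3, and the excess of 3 takes up the acidic proton of each new triketone, so both ester groups are converted into the decarboxylated equivalent of the tetraketide that alkylresorcinol synthase builds on a fatty acyl starter.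

Step 2
Reactants: 4 hexacosane-2,4,6,21,23,25-hexaone
Product: 5 5,5'-(tetradecane-1,14-diyl)bis(benzene-1,3-diol)
Conditions: KOH (2 M), MeOH–H2O 1:1, degassed, Ar, 5 mM, rt 48 h then 50 °C 2 h; cold aq HCl to pH 2
Reagents that add atoms: none
Why: Collie–Harris polyketide cyclisation (intramolecular aldol condensation, then dehydration and enolisation to the arene), in which the terminal methyl carbanion of each triketone terminus, favoured over the chain methylene by the methyl-over-methylene preference of β-diketone dianions, adds to the C6 (C21) ketone and irreversible loss of water gives the 5-alkylresorcinol, the same C2-to-C7 aldol mode as in alkylresorcinol biosynthesis.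

Step 3
Reactants: 5 5,5'-(tetradecane-1,14-diyl)bis(benzene-1,3-diol)
Product: 6 robustol (target; 20-membered diaryl ether in which one oxygen of ring A is bonded to C4 of ring B)
Conditions: CuCl2(iPr3tacn) (20 mol %; iPr3tacn = 1,4,7-triisopropyl-1,4,7-triazacyclononane), 2,6-diphenylpyridine (1 equiv), O2 (1 atm), PhMe–tBuOH 9:1, 1 mM, 40 °C; stopped at about 50 % conversion, 5 recovered and recycled
Reagents that add atoms: none
Why: Proposed new method: the basic peroxo-dicopper species formed from the divalent copper complex and O2 deprotonates the phenols to copper-bound phenoxyl species that do not escape as free radicals, so a ring A oxygen attacks ring B at C4 (para to one hydroxyl, ortho to the other, and by symmetry the same product from any of the four oxygens and four such carbons) and tautomerisation of the 4-aryloxycyclohexadienone restores the arene; the closest known reaction is the para-selective C–O oxidative coupling of ortho-unsubstituted phenols with tyrosinase-model copper–amine catalysts under O2 (the poly(phenylene oxide) coupling), and high dilution with partial conversion limits oligomers, the C–C coupled biaryl isomer and over-oxidation of the more electron-rich product.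

**Compound list**

1 | dimethyl hexadecanedioate | COC(=O)CCCCCCCCCCCCCCC(=O)OC | starting material
2 | pentane-2,4-dione (acetylacetone) | CC(=O)CC(C)=O | starting material
3 | dilithioacetylacetone (dilithium bis-enolate of pentane-2,4-dione) | [Li+].[Li+].C=C([O-])C=C(C)[O-] | intermediate
4 | hexacosane-2,4,6,21,23,25-hexaone | CC(=O)CC(=O)CC(=O)CCCCCCCCCCCCCCC(=O)CC(=O)CC(C)=O | intermediate
5 | 5,5'-(tetradecane-1,14-diyl)bis(benzene-1,3-diol) | Oc1cc(O)cc(CCCCCCCCCCCCCCc2cc(O)cc(O)c2)c1 | intermediate
6 | robustol (achiral) | Oc1cc2cc(c1)Oc1c(O)cc(O)cc1CCCCCCCCCCCCCC2 | target

**Step count**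

Total steps: 3. Longest linear sequence: 3.

**Steps most likely to fail, with fallbacks**

Step 3 (highest risk). The coupling may give mainly the C–C linked biaryl isomer, oligomers or over-oxidised material, and a useful yield is expected only at partial conversion. The fallback replaces the dehydrogenative coupling by a redox-neutral cross-coupling on a pre-functionalised ring B. It sets out from 5: NBS (1.0 equiv, CH2Cl2–MeCN, −40 °C) brominates one ring at C4, the usual site for 5-alkylresorcinols, to give 4-bromo-5-[14-(3,5-dihydroxyphenyl)tetradecyl]benzene-1,3-diol F6, separated from unreacted 5 and dibromide. Intramolecular Ullmann etherification (CuI 20 mol %, N,N-dimethylglycine, Cs2CO3, 1,4-dioxane, 1 mM, 100 °C) then joins a ring A oxygen to the brominated carbon, and the fallback comes back to the route at 6.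

Step 2. Hydroxide may give some of the 4-alkyl-5-methylresorcinol isomer (chain methylene as nucleophile), retro-Claisen cleavage, or a mixed result at the two ends. The fallback enforces regiochemistry with the full tetraketide acid. It sets out from 4: kinetic deprotonation with LiN(iPr)2 (6.5 equiv, THF, 0 °C) gives the hexalithio hexa-anion F3, metallated at both terminal methyl groups, and CO2 converts it into 3,5,7,22,24,26-hexaoxooctacosanedioic acid F4. At pH 5–7 the C2 methylene between ketone and carboxyl is the only competent nucleophile and closes onto the C7 ketone, giving 6,6'-(tetradecane-1,14-diyl)bis(2,4-dihydroxybenzoic acid) F5. Heating F5 (DMF, 120 °C) decarboxylates both rings, and the fallback comes back to the route at 5.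

Step 1. The diester may be enolised instead of acylated, or the mono-acylated dianion may precipitate and stop the second acylation. The fallback makes the same C–C bonds by alkylation instead of acylation. It sets out from 2: dianion 3 is acetylated with N-methoxy-N-methylacetamide (CC(=O)N(C)OC) to heptane-2,4,6-trione F1. LiN(iPr)2 (3 equiv, THF, 0 °C) converts F1 into its trilithio trianion F2, which is alkylated at the terminal carbanion by 1,12-dibromododecane (BrCCCCCCCCCCCCBr, 0.5 equiv); the two former methyl carbons plus twelve from the dibromide give the (CH2)14 tether, and the fallback comes back to the route at 4.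

**Further compounds**

F1 | step 1 | heptane-2,4,6-trione | CC(=O)CC(=O)CC(C)=O
F2 | step 1 | trilithium tris-enolate of heptane-2,4,6-trione | [Li+].[Li+].[Li+].C=C([O-])C=C([O-])C=C(C)[O-]
F3 | step 2 | hexalithium hexakis-enolate of hexacosane-2,4,6,21,23,25-hexaone (both terminal methyls metallated) | [Li+].[Li+].[Li+].[Li+].[Li+].[Li+].C=C([O-])C=C([O-])C=C([O-])CCCCCCCCCCCCCCC([O-])=CC([O-])=CC([O-])=C
F4 | step 2 | 3,5,7,22,24,26-hexaoxooctacosanedioic acid | OC(=O)CC(=O)CC(=O)CC(=O)CCCCCCCCCCCCCCC(=O)CC(=O)CC(=O)CC(O)=O
F5 | step 2 | 6,6'-(tetradecane-1,14-diyl)bis(2,4-dihydroxybenzoic acid) | OC(=O)c1c(O)cc(O)cc1CCCCCCCCCCCCCCc1cc(O)cc(O)c1C(O)=O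
F6 | step 3 | 4-bromo-5-[14-(3,5-dihydroxyphenyl)tetradecyl]benzene-1,3-diol | Oc1cc(O)cc(CCCCCCCCCCCCCCc2cc(O)cc(O)c2Br)c1
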